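The constants stay unknown, yet one count needs none of them. At 1.00 equiv of E, each E spent takes an X or turns a mono adduct into J, and each X lost took an E or became Z. So, in fractions of the charge, J = X + Z − E at the end of the feed and after it.

| flask | X | E | remark | time |
|---|---|---|---|---|
| north-west | 0.020 M | 1 equiv (fed, over 80 s) | the very flask that is asked about, followed so far; the fed solution adds 0.25 times the starting volume |  |
| north | 0.030 M | 1 equiv (fed, over 80 s) | run made earlier; the fed solution adds 0.25 times the starting volume |  |
| flask | 0.020 M | 1.00 equiv (fed, over 80 s) | the fed solution adds 0.25 times the starting volume | 12 min |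

| run | time / min | X / % | L / % |
|---|---|---|---|
| north-west | 0.500 | 87 | 3 |
| north-west | 1.50 | 48 | 9 |
| north-west | 3.00 | 28 | 20 |
| north-west | 4.00 | 21 | 26 |
| north-west | 6.00 | 16 | 26 |
| north | 1.50 | 41 | 11 |
| north | 3.00 | 24 | 22 |
| north | 5.00 | 17 | 24 |
| north | 6.00 | 15 | 27 |
| north | 8.00 | 12 | 26 |

(standard deviation of a reading: 1.5 percentage points)

- every charge counts on the volume at the start, and the solution that is fed holds the whole dose
- what may be going on: X + E -> G + D; X + E -> Q + D; E + G -> J + D; E + Q -> J + D; X + D -> Z; G -> L

- share of the X used up at 12 min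
- L at 12 min, in percent of the X charged
- J at 12 min, in percent of the X charged

First comes X. In the north-west run, the inverse of X climbs by 0.893 min⁻¹ between 3.00 min and 6.00 min. Carried on to 12 min, that line leaves X at 8.62%, a conversion of 91.4%. Next comes Z. Taking E as nil after 6.00 min, the X lost from there on is Z, so the first figure for J is X plus that fall, 16%.

That link is weak: Z made earlier is not counted. To reforge it, the tail is read as pseudo-first-order, with a reading of 0.103 min⁻¹. The area under X from 3.00 min to 6.00 min is 0.615 min of the charge. Earlier time is left out by judgement. Z then comes to 13.7%, and the E ledger, J as X left plus Z, stands at 22.3%. L stays with its last reading, 26%.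

The forecast, whose numbers differ a little from this reckoning, says 90%, 27% and 22%: “J was not measured, so it comes from a balance.”

The flask gives 90.2%, 29.5% and 23.5%.

    X + E → G + D (k = 1.14 M⁻¹ s⁻¹)
    X + E → Q + D (k = 0.491 M⁻¹ s⁻¹)
    E + G → J + D (k = 3.30 M⁻¹ s⁻¹)
    E + Q → J + D (k = 0.0182 M⁻¹ s⁻¹)
    X + D → Z (k = 0.0803 M⁻¹ s⁻¹)
    G → L (k = 0.0146 s⁻¹)

The ledger's 22.3% lies 1.2 percentage points below the J of the flask. At 12.0 min the flask holds X 9.83%, Z 14.5% and E 0.840% of its own charge, and the ledger filled with these gives 23.5%. The neighbour flask left until 20 min holds X 5.53%, Z 18.3% and E 0.316%, so its ledger gives 23.5%, and its J stands at 23.5%.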